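**Strategy.** The five-membered ring is read as a cyclic aldol: C1, the CH carrying the methyl ester, is the α-carbon of a β-keto ester, and C2, the hexadecyl carbinol, is a former ketone held cis to it across the ring C3=C4 double bond. Disconnecting C1–C2 unfolds the ring to methyl (Z)-3,6-dioxodocos-4-enoate, the presumed biosynthetic polyketide precursor, which is unmasked by oxidative opening of a 2,5-disubstituted furan. One catalyst-controlled intramolecular aldol addition closes the cyclopentenone, creates the quaternary carbinol and leaves the epimerisable ester centre to settle trans to the chain, giving the target directly with no protecting groups.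

Key step: step 4

Assumption: methyl 2-(furan-2-yl)acetate, hexadec-1-ene and hexadec-1-yne are taken as catalogue compounds, and the configuration at C1 is treated as thermodynamically controlled because this centre is the α-carbon of a β-keto ester.

Step 1
Reactants: 1 methyl 2-(furan-2-yl)acetate
Product: 2 methyl 2-(5-bromofuran-2-yl)acetate
Conditions: NBS (1.0 equiv), DMF, 0 °C, dark; used promptly
Reagents that add atoms: N-bromosuccinimide, O=C1CCC(=O)N1Br
Why: Electrophilic aromatic bromination of the 2-substituted furan should take place at the free α-position C5, its most nucleophilic site, under polar non-radical conditions that spare the side-chain CH2.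

Step 2
Reactants: 2 methyl 2-(5-bromofuran-2-yl)acetate; 3 hexadec-1-ene
Product: 5 methyl 2-(5-hexadecylfuran-2-yl)acetate, via B-hexadecyl-9-BBN 4 (not isolated)
Conditions: 3, 9-BBN, THF, 0 °C to rt; then 2, Pd(dppf)Cl2 (5 mol%), aq. K3PO4, DMF, 50 °C
Reagents that add atoms: none
Why: Anti-Markovnikov hydroboration of the terminal alkene followed by B-alkyl Suzuki–Miyaura coupling should form the sp2–sp3 bond, the dppf ligand suppressing β-hydride elimination and K3PO4 being mild enough for the methyl ester.

Step 3
Reactants: 5 methyl 2-(5-hexadecylfuran-2-yl)acetate
Product: 7 methyl (Z)-3,6-dioxodocos-4-enoate, via furan epoxide 6 (not isolated)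
Conditions: dimethyldioxirane (1.0 equiv, in acetone), acetone/CH2Cl2, −78 to −20 °C; volatiles removed cold, no chromatography
Reagents that add atoms: dimethyldioxirane, CC1(C)OO1
Why: Dimethyldioxirane epoxidises a ring double bond of the electron-rich 2,5-dialkylfuran and the epoxide opens spontaneously to the cis-enedione (oxidative furan ring opening), the Z geometry being inherited from the ring and the only by-product being volatile and neutral.

Step 4
Reactants: 7 methyl (Z)-3,6-dioxodocos-4-enoate
Product: 8 methyl (1R,2R)-2-hexadecyl-2-hydroxy-5-oxocyclopent-3-ene-1-carboxylate
Conditions: quinine- or quinidine-derived 9-epi-squaramide 3-{[3,5-bis(trifluoromethyl)phenyl]amino}-4-[(6′-methoxycinchonan-9-yl)amino]cyclobut-3-ene-1,2-dione (10 mol%, pseudoenantiomer giving the (2R) product), toluene, −20 °C; then short silica pad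
Reagents that add atoms: none
Why: Proposed new method: the quinuclidine nitrogen of the catalyst deprotonates the doubly activated C2 methylene of 7 while the squaramide N–H bonds bind the C6 ketone, and the Z C4=C5 double bond holds the enolate carbon within bonding distance of C6, so that carbon–carbon bond formation closes the five-membered ring in a 5-(enolexo)-exo-trig intramolecular aldol addition. The closest known reactions are the base-mediated, racemic aldol closure of furan-derived Z-1,4-enediones to 4-hydroxycyclopent-2-enones and the squaramide-catalysed enantioselective intermolecular aldol addition of 1,3-dicarbonyl compounds to activated ketones; their union in one enantioselective ring closure is the new element. The quaternary carbinol centre (2R) is set by the catalyst, which must deliver the enolate to the Si face of the C6 carbonyl; whichever pseudoenantiomeric squaramide is found to do so would be used. The C1 centre is set under thermodynamic control by enolisation of the product β-keto ester, which should place the ester trans to the hexadecyl chain and cis to the hydroxyl (O–H···O=C hydrogen bond), i.e. (1R). The step needs 1,2-addition at C6 only, secured because attack at C4 or C5 would give three- or four-membered rings, and it needs the kinetic enantiomer composition to survive, for which low temperature, an apolar solvent and removal of the catalyst on silica are meant to forestall retro-aldol reopening and loss of water.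

**Compound list**
1 | methyl 2-(furan-2-yl)acetate | COC(=O)Cc1ccco1 | starting material
2 | methyl 2-(5-bromofuran-2-yl)acetate | COC(=O)Cc1ccc(Br)o1 | intermediate
3 | hexadec-1-ene | CCCCCCCCCCCCCCC=C | starting material
4 | 9-hexadecyl-9-borabicyclo[3.3.1]nonane (B-hexadecyl-9-BBN, not isolated) | CCCCCCCCCCCCCCCCB1C2CCCC1CCC2 | intermediate
5 | methyl 2-(5-hexadecylfuran-2-yl)acetate | CCCCCCCCCCCCCCCCc1ccc(CC(=O)OC)o1 | intermediate
6 | methyl 2-(1-hexadecyl-2,6-dioxabicyclo[3.1.0]hex-3-en-3-yl)acetate (furan epoxide, racemic, not isolated) | CCCCCCCCCCCCCCCCC12OC1C=C(CC(=O)OC)O2 | intermediate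
7 | methyl (Z)-3,6-dioxodocos-4-enoate | CCCCCCCCCCCCCCCCC(=O)/C=C\C(=O)CC(=O)OC | intermediate
8 | methyl (1R,2R)-2-hexadecyl-2-hydroxy-5-oxocyclopent-3-ene-1-carboxylate | CCCCCCCCCCCCCCCC[C@@]1(O)C=CC(=O)[C@@H]1C(=O)OC | target

**Step count and risks**
Total step count: 4. Longest linear sequence: 4 steps (from 1).

Steps most likely to fail:

1. Step 4 (Proposed new method). The catalyst may discriminate the two faces of the C6 ketone insufficiently, or the enantiopurity may erode through reversible ring opening and reclosure. Base-induced loss of water followed by dimerisation of the resulting cyclopentadienone is a further drain. Fallback: from 7, the ring would be closed without stereocontrol by the known base-mediated intramolecular aldol addition (Et3N, 0.2 equiv, CH2Cl2, 0 °C). This should give the racemate, that is 8 together with its enantiomer methyl (1S,2S)-2-hexadecyl-2-hydroxy-5-oxocyclopent-3-ene-1-carboxylate F1. The two would be separated by preparative HPLC on a cellulose tris(3,5-dimethylphenylcarbamate) stationary phase (hexane/2-propanol), and the route comes back at 8.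

2. Step 3. Over-oxidation at the enolisable β-keto ester methylene, Z-to-E isomerisation of the enedione, or premature uncatalysed (racemic) ring closure on concentration may occur. Fallback: from 5, sensitised photooxygenation (O2, 5,10,15,20-tetraphenylporphyrin, visible light, CH2Cl2, −78 °C) should give, by [4+2] cycloaddition of singlet oxygen, the endoperoxide methyl 2-(4-hexadecyl-2,3,7-trioxabicyclo[2.2.1]hept-5-en-1-yl)acetate F2. Me2S would reduce it at −78 °C under neutral conditions, and the route comes back at 7.

3. Step 2. The sensitive 2-bromofuran may decompose or be protodehalogenated under the warm aqueous basic conditions, and transmetalation of the alkylborane may be slow enough for β-hydride elimination to compete. Fallback: from 2, Sonogashira coupling with hexadec-1-yne (Pd(PPh3)2Cl2, CuI, Et3N, THF, rt) should give methyl 2-[5-(hexadec-1-yn-1-yl)furan-2-yl]acetate F3. Hydrogenation of the triple bond (H2, Pd/C, EtOAc, rt, stopped after two equivalents of hydrogen) would then come back to the route at 5.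

**Further compounds**
F1 | step 4 | methyl (1S,2S)-2-hexadecyl-2-hydroxy-5-oxocyclopent-3-ene-1-carboxylate | CCCCCCCCCCCCCCCC[C@]1(O)C=CC(=O)[C@H]1C(=O)OC
F2 | step 3 | methyl 2-(4-hexadecyl-2,3,7-trioxabicyclo[2.2.1]hept-5-en-1-yl)acetate | COC(=O)CC12OOC(CCCCCCCCCCCCCCCC)(O1)C=C2
F3 | step 2 | methyl 2-[5-(hexadec-1-yn-1-yl)furan-2-yl]acetate | CCCCCCCCCCCCCCC#Cc1ccc(CC(=O)OC)o1
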